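## Retrosynthetic overview

1. Target 20 ⇐ butenolide 16 (ent-19-hydroxylabda-8(17),13-dien-15,16-olide): hydroxide opens the lactone, then O16 and O19 are acetylated. The ring supplies the 13Z geometry.
2. 16 ⇐ furan 10 by making the C15–O bond (C–H borylation at the open furan α-position, then boron-to-oxygen oxidation). 10 ⇐ andrograpanin 8 (the 16,15-olide) by i-Bu2AlH reduction and aromatisation. Net result: the lactone carbonyl moves from C16 to C15.
3. 8 ⇐ andrographolide 1 by removing O3 (radical cleavage of a 3,19-thionocarbonate) and O14 (SN2′ hydride displacement of the 14-acetate).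
4. Ring order: no carbocycle is built. The trans-decalin with C4, C5, C9, C10 and the exocyclic alkene comes intact from 1; only the heterocycle is reshaped (16,15-olide → furan → 15,16-olide → opened).

Assumption: andrographolide, the bulk-extracted ent-labdane of Andrographis paniculata, counts as a cheap commercial starting material, and operations run in one flask without isolation count as one step.

## Route

Step 1
Reactants: 1 andrographolide; 2 1,1'-thiocarbonyldiimidazole; 3 acetic anhydride
Product: 5 14-O-acetyl-3,19-O-thiocarbonylandrographolide, via cyclic thionocarbonate 4 (not isolated)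
Conditions: TCDI (1.15 equiv), DMAP (0.1 equiv), THF, 50 °C; then Ac2O (3 equiv), pyridine, 0 → 23 °C
Reagents that add atoms: 1,1'-thiocarbonyldiimidazole (2), S=C(n1ccnc1)n1ccnc1; acetic anhydride (3), CC(=O)OC(C)=O
Why: Thiocarbonyl transfer (cyclic thionocarbonate formation) favours the 3,19-diol because the primary C19–OH is acylated first and the adjacent C3–OH closes a six-membered ring faster than the lone C14–OH reacts; the remaining C14–OH is then O-acetylated (nucleophilic acyl substitution), the excess Ac2O also capping the liberated imidazole so that it cannot add to C12, and no stereocentre is touched.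

Step 2
Reactants: 5 14-O-acetyl-3,19-O-thiocarbonylandrographolide
Product: 7 14-O-acetyl-3-deoxyandrographolide, via S-silyl thiocarbonate 6 (not isolated)
Conditions: (Me3Si)3SiH (1.3 equiv), AIBN (0.2 equiv), toluene, 85 °C; then MeOH, 23 °C
Reagents that add atoms: none
Why: Barton–McCombie-type radical deoxygenation of a cyclic thionocarbonate: the silyl radical adds to sulfur, β-scission breaks the C3–O bond because that gives the secondary radical (the primary C19–O bond stays), hydrogen-atom transfer caps C3 (its stereocentre is deliberately erased), and methanolysis of the S–Si bond followed by loss of COS frees the C19 alcohol.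

Step 3
Reactants: 7 14-O-acetyl-3-deoxyandrographolide
Product: 8 andrograpanin [ent-19-hydroxylabda-8(17),13-dien-16,15-olide]
Conditions: NaBH4 (1.0 equiv), THF–t-BuOH (4:1), 0 → 23 °C
Reagents that add atoms: none
Why: Conjugate hydride addition to C12 of the alkylidene lactone followed by E1cB loss of the C14 acetate (the SN2′-type reduction known for Morita–Baylis–Hillman acetates) moves the alkene into the ring as C13=C14, removes the C14 stereocentre and fixes C15 and C16 cis across the new alkene.

Step 4
Reactants: 8 andrograpanin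
Product: 10 ent-15,16-epoxylabda-8(17),13(16),14-trien-19-ol (the 3-substituted furan), via lactol 9 (not isolated)
Conditions: i-Bu2AlH (2.5 equiv), CH2Cl2, −78 °C; then 1 M HCl, THF, 0 °C, 15 min
Reagents that add atoms: none
Why: Standard butenolide-to-furan conversion: 1,2-reduction of the lactone by i-Bu2AlH stops at the lactol, which loses water under brief acid treatment and aromatises to the 3-substituted furan; no stereocentre is involved.

Step 5
Reactants: 10 furan alcohol; 11 pinacolborane; 12 bis(pinacolato)diboron; 13 hydrogen peroxide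
Product: 16 ent-19-hydroxylabda-8(17),13-dien-15,16-olide, via O-boryl furan 14 (not isolated), via C15-boryl O-boryl furan 15 (not isolated)
Conditions: [Ir(OMe)(cod)]2 (1.5 mol %), dtbpy (3 mol %), HBpin (1.1 equiv) then B2pin2 (1.0 equiv), THF, 23 °C; then 30 % H2O2, pH 7 phosphate buffer, 0 °C; then Et3N (0.2 equiv), CH2Cl2, 23 °C
Reagents that add atoms: pinacolborane (11), CC1(C)OBOC1(C)C; bis(pinacolato)diboron (12), CC1(C)OB(OC1(C)C)B1OC(C)(C)C(C)(C)O1; hydrogen peroxide (13), OO
Why: Proposed new method: a site-controlled furan-to-butenolide oxygenation in which, after the free alcohol is masked in the flask as its O-Bpin ether, the trivalent iridium tris(boryl)–dtbpy catalyst cleaves the only unhindered α-C–H bond of the 3-alkylfuran (C15–H; C16–H is flanked by the side chain) by the usual sterically governed oxidative addition/reductive elimination, peroxide turns the C15–B bond into the C15–O bond by 1,2-migration from boron to oxygen, and hydrolysis followed by Et3N-mediated tautomerisation gives the conjugated 15,16-olide; the boron and pinacol atoms of 11 and 12 are carried only by 14 and 15 and leave as boric acid and pinacol, so 16 keeps just the oxygen atom of 13; the closest known reaction type is iridium-catalysed arene C–H borylation followed by oxidation to phenols, which to my knowledge has not been used to convert a 3-alkylfuran into a 4-alkylbutenolide; no stereocentre is formed and the ring holds C15 and C16 cis.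

Step 6
Reactants: 16 ent-19-hydroxylabda-8(17),13-dien-15,16-olide; 17 potassium hydroxide; 3 acetic anhydride
Product: 20 (13Z)-16,19-diacetoxy-ent-labda-8(17),13-dien-15-oic acid (CNP0181814.1), via potassium hydroxy-enoate 18 (not isolated), via potassium diacetoxy-enoate 19 (not isolated)
Conditions: KOH (1.0 equiv), THF–H2O, 0 °C, then evaporate and dry; KN(SiMe3)2 (2.1 equiv), 18-crown-6, THF, −78 °C; Ac2O (2.2 equiv), −78 → −30 °C; then 1 M HCl to pH 3, 0 °C
Reagents that add atoms: potassium hydroxide (17), [K+].[OH-]; acetic anhydride (3), CC(=O)OC(C)=O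
Why: Lactone saponification followed by alkoxide acylation: hydroxide opens the butenolide with retention of the Z alkene, the two potassium alkoxides made from 18 are acetylated by Ac2O at −78 °C far faster than the carboxylate can form a mixed anhydride, and once O16 carries its acetate the acid released on cold acidification can no longer close back to the lactone.

## Compound list

1 | andrographolide, ent-3,14,19-trihydroxylabda-8(17),12E-dien-16,15-olide (3R,4R,5S,9R,10S,14S) | C=C1CC[C@@H]2[C@](C)(CO)[C@H](O)CC[C@@]2(C)[C@@H]1C/C=C1/C(=O)OC[C@H]1O | starting material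
2 | 1,1'-thiocarbonyldiimidazole | S=C(n1ccnc1)n1ccnc1 | starting material
3 | acetic anhydride | CC(=O)OC(C)=O | starting material
4 | 3,19-O-thiocarbonylandrographolide (six-membered cyclic thionocarbonate across O3 and O19, free 14-OH) | C=C1CC[C@@H]2[C@]3(C)COC(=S)O[C@@H]3CC[C@@]2(C)[C@@H]1C/C=C1/C(=O)OC[C@H]1O | intermediate (not isolated)
5 | 14-O-acetyl-3,19-O-thiocarbonylandrographolide | C=C1CC[C@@H]2[C@]3(C)COC(=S)O[C@@H]3CC[C@@]2(C)[C@@H]1C/C=C1/C(=O)OC[C@H]1OC(C)=O | intermediate
6 | 14-O-acetyl-3-deoxyandrographolide 19-O-carbonyl S-[tris(trimethylsilyl)silyl] thiocarbonate | C=C1CC[C@@H]2[C@](C)(COC(=O)S[Si]([Si](C)(C)C)([Si](C)(C)C)[Si](C)(C)C)CCC[C@@]2(C)[C@@H]1C/C=C1/C(=O)OC[C@H]1OC(C)=O | intermediate (not isolated)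
7 | 14-O-acetyl-3-deoxyandrographolide, ent-14-acetoxy-19-hydroxylabda-8(17),12E-dien-16,15-olide (4R,5S,9R,10S,14S) | C=C1CC[C@@H]2[C@](C)(CO)CCC[C@@]2(C)[C@@H]1C/C=C1/C(=O)OC[C@H]1OC(C)=O | intermediate
8 | andrograpanin, ent-19-hydroxylabda-8(17),13-dien-16,15-olide (side chain ends in a 3-substituted furan-2(5H)-one) | C=C1CC[C@@H]2[C@](C)(CO)CCC[C@@]2(C)[C@@H]1CCC1=CCOC1=O | intermediate
9 | lactol of 8, 3-substituted 2,5-dihydrofuran-2-ol (C16 epimers) | C=C1CC[C@@H]2[C@](C)(CO)CCC[C@@]2(C)[C@@H]1CCC1=CCOC1O | intermediate (not isolated)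
10 | ent-15,16-epoxylabda-8(17),13(16),14-trien-19-ol (side chain ends in a furan-3-yl group) | C=C1CC[C@@H]2[C@](C)(CO)CCC[C@@]2(C)[C@@H]1CCc1ccoc1 | intermediate
11 | pinacolborane | CC1(C)OBOC1(C)C | starting material
12 | bis(pinacolato)diboron | CC1(C)OB(OC1(C)C)B1OC(C)(C)C(C)(C)O1 | starting material
13 | hydrogen peroxide | OO | starting material
14 | 19-O-(pinacolatoboryl) ether of furan 10 | C=C1CC[C@@H]2[C@](C)(COB3OC(C)(C)C(C)(C)O3)CCC[C@@]2(C)[C@@H]1CCc1ccoc1 | intermediate (not isolated)
15 | 19-O-(pinacolatoboryl) ether of 10 bearing a pinacolatoboryl group at furan C15 (5-boryl-3-alkylfuran) | C=C1CC[C@@H]2[C@](C)(COB3OC(C)(C)C(C)(C)O3)CCC[C@@]2(C)[C@@H]1CCc1coc(B2OC(C)(C)C(C)(C)O2)c1 | intermediate (not isolated)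
16 | ent-19-hydroxylabda-8(17),13-dien-15,16-olide (side chain ends in a 4-substituted furan-2(5H)-one) | C=C1CC[C@@H]2[C@](C)(CO)CCC[C@@]2(C)[C@@H]1CCC1=CC(=O)OC1 | intermediate
17 | potassium hydroxide | [K+].[OH-] | starting material
18 | potassium (13Z)-16,19-dihydroxy-ent-labda-8(17),13-dien-15-oate | C=C1CC[C@@H]2[C@](C)(CO)CCC[C@@]2(C)[C@@H]1CC/C(=C/C(=O)[O-])CO.[K+] | intermediate (not isolated)
19 | potassium (13Z)-16,19-diacetoxy-ent-labda-8(17),13-dien-15-oate | C=C1CC[C@@H]2[C@](C)(COC(C)=O)CCC[C@@]2(C)[C@@H]1CC/C(=C/C(=O)[O-])COC(C)=O.[K+] | intermediate (not isolated)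
20 | (13Z)-16,19-diacetoxy-ent-labda-8(17),13-dien-15-oic acid, i.e. (2Z)-4-acetoxy-3-{2-[(1R,4aS,5R,8aS)-5-(acetoxymethyl)-5,8a-dimethyl-2-methylidenedecahydronaphthalen-1-yl]ethyl}but-2-enoic acid | C=C1CC[C@@H]2[C@](C)(COC(C)=O)CCC[C@@]2(C)[C@@H]1CC/C(=C/C(=O)O)COC(C)=O | target

## Step count and risk

Total step count: 6. Longest linear sequence: 6 (fully linear from andrographolide).

The three steps most likely to fail:

**Step 5 (the proposed new step).** Risks are incomplete site selectivity between C15–H and C16–H, competing borylation of the exocyclic alkene, and protodeboronation before oxidation. The C16-borylated minor isomer would oxidise to 8 and could be recycled through step 4. The fallback uses known chemistry and sets out from furan 10: dye-sensitised photo-oxygenation (O2, tetraphenylporphyrin, visible light, i-Pr2NEt, CH2Cl2, −78 °C; [4+2] addition of singlet oxygen, then base-directed Kornblum–DeLaMare fragmentation at the less hindered C15–H) gives the γ-hydroxybutenolide ent-16,19-dihydroxylabda-8(17),13-dien-15,16-olide F4. NaBH4 (EtOH, 0 °C, then dilute HCl) reduces its masked C16 aldehyde and the hydroxy acid closes to 16, where the route is rejoined.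

**Step 6.** Risks are relactonisation to 16 (or its 19-acetate) if the carboxylate is activated before O16 is capped, and γ-deprotonation by the strong base. The fallback never makes the free γ-hydroxy acid and sets out from 16: LiAlH4 (THF, 0 °C) reduces the lactone to (13Z)-ent-labda-8(17),13-diene-15,16,19-triol F5. Ac2O/pyridine/DMAP gives (13Z)-15,16,19-triacetoxy-ent-labda-8(17),13-diene F6. Candida antarctica lipase B (pH 7 buffer/acetone) hydrolyses only the unhindered C15 acetate to give (13Z)-16,19-diacetoxy-ent-labda-8(17),13-dien-15-ol F7. MnO2 (CH2Cl2) oxidises the allylic alcohol to (13Z)-16,19-diacetoxy-ent-labda-8(17),13-dien-15-al F8, and Pinnick oxidation (NaClO2, NaH2PO4, 2-methyl-2-butene, t-BuOH/H2O) gives 20, where the route is rejoined.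

**Step 1.** Risks are that the allylic C14–OH competes for TCDI, and that amine bases trigger SN2′ addition or elimination of the 14-acetate. The fallback protects first and sets out from 1: 2,2-dimethoxypropane/PPTS gives 3,19-O-isopropylideneandrographolide F1. Ac2O/Et3N/DMAP gives 14-O-acetyl-3,19-O-isopropylideneandrographolide F2. Aqueous acetic acid removes the acetal to give 14-O-acetylandrographolide F3, whose only remaining diol is closed with TCDI/DMAP (toluene, 60 °C) to give 5, where the route is rejoined.

## Further compounds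

F1 | step 1 | 3,19-O-isopropylideneandrographolide | C=C1CC[C@@H]2[C@]3(C)COC(C)(C)O[C@@H]3CC[C@@]2(C)[C@@H]1C/C=C1/C(=O)OC[C@H]1O
F2 | step 1 | 14-O-acetyl-3,19-O-isopropylideneandrographolide | C=C1CC[C@@H]2[C@]3(C)COC(C)(C)O[C@@H]3CC[C@@]2(C)[C@@H]1C/C=C1/C(=O)OC[C@H]1OC(C)=O
F3 | step 1 | 14-O-acetylandrographolide | C=C1CC[C@@H]2[C@](C)(CO)[C@H](O)CC[C@@]2(C)[C@@H]1C/C=C1/C(=O)OC[C@H]1OC(C)=O
F4 | step 5 | ent-16,19-dihydroxylabda-8(17),13-dien-15,16-olide (γ-hydroxybutenolide, C16 epimers) | C=C1CC[C@@H]2[C@](C)(CO)CCC[C@@]2(C)[C@@H]1CCC1=CC(=O)OC1O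
F5 | step 6 | (13Z)-ent-labda-8(17),13-diene-15,16,19-triol | C=C1CC[C@@H]2[C@](C)(CO)CCC[C@@]2(C)[C@@H]1CC/C(=C/CO)CO
F6 | step 6 | (13Z)-15,16,19-triacetoxy-ent-labda-8(17),13-diene | C=C1CC[C@@H]2[C@](C)(COC(C)=O)CCC[C@@]2(C)[C@@H]1CC/C(=C/COC(C)=O)COC(C)=O
F7 | step 6 | (13Z)-16,19-diacetoxy-ent-labda-8(17),13-dien-15-ol | C=C1CC[C@@H]2[C@](C)(COC(C)=O)CCC[C@@]2(C)[C@@H]1CC/C(=C/CO)COC(C)=O
F8 | step 6 | (13Z)-16,19-diacetoxy-ent-labda-8(17),13-dien-15-al | C=C1CC[C@@H]2[C@](C)(COC(C)=O)CCC[C@@]2(C)[C@@H]1CC/C(=C/C=O)COC(C)=O
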